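(All runs are simulated for an exercise; noise was put on by code.)

The constants of the two substrates are unknown, but their ratio can be read from the runs.

| flask | left-handed substrate | right-handed substrate | gas | free catalyst | added ligand | remark | time |
|---|---|---|---|---|---|---|---|
| Tuesday's | 1.0 × 10⁻⁴ M | 1.0 × 10⁻⁴ M | 0.018 mM (held) | 0.1 mol% | 0.66 µM | run made earlier |  |
| Sunday's | 1.5 × 10⁻⁴ M | 1.5 × 10⁻⁴ M | 0.018 mM (held) | 0.1 mol% | 0.66 µM | run made earlier |  |
| Wednesday's | 2.0 × 10⁻⁴ M | 2.0 × 10⁻⁴ M | 0.018 mM (held) | 0.2 mol% | 0.66 µM | run made earlier |  |
| flask | 2.0 × 10⁻⁴ M | 2.0 × 10⁻⁴ M | 0.018 mM (held) | 0.1 mol% | 0.66 µM |  | 3.0 min |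

- Tuesday's (time / min: right-handed substrate / %, left-handed substrate / %): 0.200: 41.8, 23.2; 0.500: 33.7, 8.6; 1.00: 22.0, 2.5; 1.50: 17.0, 0.2; 2.00: 14.7, 0.7; 3.00: 11.8, 0.9; 4.00: 9.1, 0
- Sunday's (time / min: right-handed substrate / %, left-handed substrate / %): 0.200: 40.9, 22.6; 0.500: 28.9, 7.1; 1.00: 16.8, 1.1; 1.50: 9.3, 0.8; 2.00: 9.0, 0; 3.00: 5.9, 0; 4.00: 4.8, 0
- Wednesday's (time / min: right-handed substrate / %, left-handed substrate / %): 0.333: 26.8, 3.7; 0.833: 6.8, 0; 1.50: 2.1, 0; 2.50: 0, 0; 4.00: 1.8, 0

(standard deviation of a reading: 1 percentage point)

- free catalyst is single-handed; left-handed substrate and right-handed substrate are mirror images of each other, charged as a racemate, each of them at the stated concentration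
- at the start none of the gas is in solution

1. whether the excess of right-handed substrate over left-handed substrate among what is left of the two reaches 99 % by 3.0 min (no / yes)
2. the highest excess of right-handed substrate over left-handed substrate among what is left of the two up to 3.0 min

What is the zero of the scale? The mirror-image case. Let x be what is left of a substrate as a fraction of its own charge. With equal constants, x_L equals x_R, and a racemate keeps zero excess at any conversion.

And here? Suppose each substrate goes first order in itself on one shared catalyst, a pseudo-first-order picture. Dividing the two rate laws then removes time and catalyst, so x_L equals x_R raised to the power s. Sunday's readings at 0.500 min and Wednesday's at 0.333 min give on average 3.87, a reading with its scatter, for the selectivity factor s, defined as ln x_L over ln x_R.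

What does the wanted excess require? The excess is (x_R − x_L)/(x_R + x_L). Setting it to 99 % and using the rule, I reckon a threshold: right-handed substrate must fall to 7.90 % of the two charged together.

But time is missing from that rule, so can a run still stand above the threshold at a given time? Yes. At 3.00 min, Tuesday's run read 11.8 % of right-handed substrate, above it, and Sunday's read 5.9 %, below it, at the same loading. From Tuesday's run to Sunday's the charge rose and that reading fell; the new flask has Sunday's loading and a larger charge than Sunday's, so I commit to yes. If it merely matched Sunday's reading, the excess would be 99.6 %.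

The forecast says yes, with a top of 99.6 %, and adds “this is likely but not certain”.

The new flask gives yes, with a top of 99.9 %.

    free catalyst + left-handed substrate ⇌ catalyst intermediate A (K = 2600 /M, k = 7.00 × 10⁶ /M/s)
    free catalyst + right-handed substrate ⇌ catalyst intermediate B (K = 2500 /M, k = 2.90 × 10⁷ /M/s)
    partner + catalyst intermediate A → free catalyst + left-handed product (k = 3.20 × 10⁷ /M/s)
    partner + catalyst intermediate B → free catalyst + right-handed product (k = 7.40 × 10⁶ /M/s)
    gas ⇌ partner, rate k5*(csat - [partner]) (kL = 1.50 /s)
    free catalyst + added ligand ⇌ idle complex (K = 7.60 × 10⁵ /M, k = 56000 /M/s)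
    free catalyst → spent catalyst (k = 0.0170 /s)

The new flask passed 99 % at 1.51 min, with 7.78 % of right-handed substrate left, beside the threshold of 7.90 %. At 3.00 min it held 2.96 % of right-handed substrate. On Tuesday's run the same threshold lies under the last reading, 9.1 % at 4.00 min, by 1.2 percentage points.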